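**Retrosynthetic overview**

1. Numbering: C1 is the amide carbonyl, C15 the benzylic carbon and C16–C21 the arene. The lactam nitrogen sits on C20, next to the C21 oxygen, so the 19-membered ring (N, C1–C16, C21, C20) is opened at the aryl N–C20 bond. It is closed last by intramolecular copper-catalysed amidation of a C20 bromide with the finished primary (2E,4Z)-dienamide C1–C5.
2. Dienamide: C2=C3 by a stabilised Wittig reaction, C4=C5 by Still–Gennari olefination of the C5 aldehyde; C6/C7 by a syn glycolate aldol on the C7 enal; C8=C9 by Wittig olefination of the C9 aldehyde.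
3. C10/C11 by (Z)-crotylboration of the C11 α-silyloxy aldehyde; C12 by allylboration of the C12 aldehyde and one-carbon trimming; C14/C15 by (Z)-crotylboration of 3-bromo-2,5-bis(methoxymethoxy)benzaldehyde.
4. Ring order: the benzene ring is bought; the macrolactam is the only ring formed (step 25); the C7 carbamate and removal of the silyl and methoxymethyl groups follow.

Key step: step 25

Remark on the chemistry: atom numbers follow the target throughout; alkene 13 should form as an E/Z mixture (E drawn), and both isomers give aldehyde 15.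

**Route**

Step 1
Reactants: 1 2,5-dihydroxybenzaldehyde
Product: 2 3-bromo-2,5-dihydroxybenzaldehyde
Conditions: Br2, CHCl3, 0 °C → rt
Reagents that add atoms: bromine, BrBr
Why: Electrophilic aromatic bromination should go to C3, which is ortho to the 2-hydroxyl and meta to the formyl group, whereas both positions ortho to the 5-hydroxyl are deactivated by the ortho/para formyl group.

Step 2
Reactants: 2 3-bromo-2,5-dihydroxybenzaldehyde
Product: 3 3-bromo-2,5-bis(methoxymethoxy)benzaldehyde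
Conditions: MOMCl, i-Pr2NEt, CH2Cl2, 0 °C → reflux
Reagents that add atoms: chloromethyl methyl ether, COCCl
Why: O-alkylation of both phenols gives base-stable acetals that should survive every step up to the final acid treatment and that place a coordinating oxygen next to the bromide.

Step 3
Reactants: 3 3-bromo-2,5-bis(methoxymethoxy)benzaldehyde
Product: 5 (1R,2S)-1-[3-bromo-2,5-bis(methoxymethoxy)phenyl]-2-methylbut-3-en-1-ol, via diisopinocampheylborinate ester 4 (not isolated)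
Conditions: cis-2-butene, n-BuLi, KOt-Bu, THF, −78 → −45 °C; (+)-Ipc2BOMe [from (−)-α-pinene], −78 °C; BF3·OEt2; 3, −78 °C; then NaOH, H2O2, 0 °C → rt
Reagents that add atoms: (Z)-but-2-ene, C/C=C\C (transferred as B-[(Z)-but-2-enyl]diisopinocampheylborane, C/C=C\CB([C@H]1C[C@H]2C[C@@H]([C@@H]1C)C2(C)C)[C@H]1C[C@H]2C[C@@H]([C@@H]1C)C2(C)C)
Why: Brown asymmetric (Z)-crotylboration through a chair Zimmerman–Traxler transition state should give the syn C14-methyl/C15-hydroxyl pair, the isopinocampheyl groups of the (−)-α-pinene series directing attack to the Re face of the aldehyde (15R, 14S).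

Step 4
Reactants: 5 (1R,2S)-1-[3-bromo-2,5-bis(methoxymethoxy)phenyl]-2-methylbut-3-en-1-ol
Product: 6 1-bromo-3-[(1R,2S)-1-methoxy-2-methylbut-3-en-1-yl]-2,5-bis(methoxymethoxy)benzene
Conditions: NaH, MeI, THF/DMF, 0 °C → rt
Reagents that add atoms: iodomethane, CI
Why: Williamson etherification of the benzylic alkoxide installs the C15 methyl ether; with no carbonyl β to the oxygen there is no retro-aldol or epimerisation pathway.

Step 5
Reactants: 6 1-bromo-3-[(1R,2S)-1-methoxy-2-methylbut-3-en-1-yl]-2,5-bis(methoxymethoxy)benzene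
Product: 8 (3S,4R)-4-[3-bromo-2,5-bis(methoxymethoxy)phenyl]-4-methoxy-3-methylbutan-1-ol, via B-alkyl-9-borabicyclononane 7 (not isolated)
Conditions: 9-BBN, THF, 0 °C → rt; then NaOH, H2O2, 0 °C
Reagents that add atoms: hydrogen peroxide, OO
Why: Anti-Markovnikov hydroboration with the bulky borane places boron on the terminal carbon (C12) and oxidation with retention gives the primary alcohol, leaving the aryl bromide and acetals untouched.

Step 6
Reactants: 8 (3S,4R)-4-[3-bromo-2,5-bis(methoxymethoxy)phenyl]-4-methoxy-3-methylbutan-1-ol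
Product: 9 (3S,4R)-4-[3-bromo-2,5-bis(methoxymethoxy)phenyl]-4-methoxy-3-methylbutanal
Conditions: Dess–Martin periodinane, CH2Cl2, 0 °C → rt
Reagents that add atoms: none
Why: Dess–Martin oxidation stops at the aldehyde, and the nearest stereocentre (C14) is β to the carbonyl and cannot epimerise.

Step 7
Reactants: 9 (3S,4R)-4-[3-bromo-2,5-bis(methoxymethoxy)phenyl]-4-methoxy-3-methylbutanal
Product: 11 (4R,6S,7R)-7-[3-bromo-2,5-bis(methoxymethoxy)phenyl]-7-methoxy-6-methylhept-1-en-4-ol, via diisopinocampheylborinate ester 10 (not isolated)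
Conditions: (+)-Ipc2BOMe, allylMgBr, Et2O, 0 °C → rt; 9, −78 °C; then NaOH, H2O2, 0 °C → rt
Reagents that add atoms: allylmagnesium bromide, C=CC[Mg]Br (transferred as B-allyldiisopinocampheylborane, C=CCB([C@H]1C[C@H]2C[C@@H]([C@@H]1C)C2(C)C)[C@H]1C[C@H]2C[C@@H]([C@@H]1C)C2(C)C)
Why: Brown asymmetric allylboration through a chair transition state sets the C12 carbinol under reagent control (Re-face attack), the remote C14 centre exerting little bias.

Step 8
Reactants: 11 (4R,6S,7R)-7-[3-bromo-2,5-bis(methoxymethoxy)phenyl]-7-methoxy-6-methylhept-1-en-4-ol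
Product: 12 tert-butyl{[(4R,6S,7R)-7-[3-bromo-2,5-bis(methoxymethoxy)phenyl]-7-methoxy-6-methylhept-1-en-4-yl]oxy}dimethylsilane
Conditions: TBSCl, imidazole, DMF, rt
Reagents that add atoms: tert-butyldimethylsilyl chloride, CC(C)(C)[Si](C)(C)Cl
Why: Silylation of the unhindered secondary alcohol gives the robust C12 silyl ether that is carried to the end of the route.

Step 9
Reactants: 12 tert-butyl{[(4R,6S,7R)-7-[3-bromo-2,5-bis(methoxymethoxy)phenyl]-7-methoxy-6-methylhept-1-en-4-yl]oxy}dimethylsilane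
Product: 13 tert-butyl{[(2E,4S,6S,7R)-7-[3-bromo-2,5-bis(methoxymethoxy)phenyl]-7-methoxy-6-methylhept-2-en-4-yl]oxy}dimethylsilane
Conditions: RuHCl(CO)(PPh3)3 (5 mol%), toluene, 80 °C
Reagents that add atoms: none
Why: Ruthenium hydride olefin isomerisation (hydrometalation, then β-hydride elimination) should move the terminal double bond one position to the more stable 1,2-disubstituted alkene next to C12 without touching a stereocentre.

Step 10
Reactants: 13 tert-butyl{[(2E,4S,6S,7R)-7-[3-bromo-2,5-bis(methoxymethoxy)phenyl]-7-methoxy-6-methylhept-2-en-4-yl]oxy}dimethylsilane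
Product: 15 (2S,4S,5R)-5-[3-bromo-2,5-bis(methoxymethoxy)phenyl]-2-[(tert-butyldimethylsilyl)oxy]-5-methoxy-4-methylpentanal, via vicinal diol 14 (not isolated)
Conditions: OsO4 (cat.), NaIO4, 2,6-lutidine, dioxane/H2O, rt
Reagents that add atoms: osmium tetroxide, O=[Os](=O)(=O)=O; sodium periodate, [Na+].[O-]I(=O)(=O)=O (source of the carbonyl oxygen)
Why: Lemieux–Johnson cleavage (osmylation, then periodate scission) of the only alkene gives the C11 aldehyde with its α-silyloxy centre intact under near-neutral conditions, and unlike ozone it spares the electron-rich arene.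

Step 11
Reactants: 15 (2S,4S,5R)-5-[3-bromo-2,5-bis(methoxymethoxy)phenyl]-2-[(tert-butyldimethylsilyl)oxy]-5-methoxy-4-methylpentanal
Product: 17 (3S,4R,5S,7S,8R)-8-[3-bromo-2,5-bis(methoxymethoxy)phenyl]-5-[(tert-butyldimethylsilyl)oxy]-8-methoxy-3,7-dimethyloct-1-en-4-ol, via diisopinocampheylborinate ester 16 (not isolated)
Conditions: cis-2-butene, n-BuLi, KOt-Bu, THF, −78 → −45 °C; (+)-Ipc2BOMe, −78 °C; BF3·OEt2; 15, −78 °C; then NaOH, H2O2, 0 °C → rt
Reagents that add atoms: (Z)-but-2-ene, C/C=C\C (transferred as B-[(Z)-but-2-enyl]diisopinocampheylborane, C/C=C\CB([C@H]1C[C@H]2C[C@@H]([C@@H]1C)C2(C)C)[C@H]1C[C@H]2C[C@@H]([C@@H]1C)C2(C)C)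
Why: Brown (Z)-crotylboration gives the 10,11-syn pair through a chair transition state, and the Re-face preference of the reagent coincides with the Felkin/Cornforth preference of the α-silyloxy aldehyde for the 11,12-anti product (matched pair: 10S, 11R).

Step 12
Reactants: 17 (3S,4R,5S,7S,8R)-8-[3-bromo-2,5-bis(methoxymethoxy)phenyl]-5-[(tert-butyldimethylsilyl)oxy]-8-methoxy-3,7-dimethyloct-1-en-4-ol
Product: 18 (3S,4R,5S,7S,8R)-8-[3-bromo-2,5-bis(methoxymethoxy)phenyl]-4,5-bis[(tert-butyldimethylsilyl)oxy]-8-methoxy-3,7-dimethyloct-1-ene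
Conditions: TBSOTf, 2,6-lutidine, CH2Cl2, −78 → 0 °C
Reagents that add atoms: tert-butyldimethylsilyl triflate, CC(C)(C)[Si](C)(C)OS(=O)(=O)C(F)(F)F
Why: The silyl triflate with a hindered base silylates the crowded C11 hydroxyl; a 1,2-silyl shift between O11 and O12 would lead to the same bis-silyl ether.

Step 13
Reactants: 18 (3S,4R,5S,7S,8R)-8-[3-bromo-2,5-bis(methoxymethoxy)phenyl]-4,5-bis[(tert-butyldimethylsilyl)oxy]-8-methoxy-3,7-dimethyloct-1-ene
Product: 20 (2R,3R,4S,6S,7R)-7-[3-bromo-2,5-bis(methoxymethoxy)phenyl]-3,4-bis[(tert-butyldimethylsilyl)oxy]-7-methoxy-2,6-dimethylheptanal, via vicinal diol 19 (not isolated)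
Conditions: OsO4 (cat.), NaIO4, 2,6-lutidine, dioxane/H2O, rt
Reagents that add atoms: osmium tetroxide, O=[Os](=O)(=O)=O; sodium periodate, [Na+].[O-]I(=O)(=O)=O (source of the carbonyl oxygen)
Why: Lemieux–Johnson cleavage of the vinyl group, the only alkene present, gives the C9 aldehyde under buffered conditions that should not epimerise C10.

Step 14
Reactants: 20 (2R,3R,4S,6S,7R)-7-[3-bromo-2,5-bis(methoxymethoxy)phenyl]-3,4-bis[(tert-butyldimethylsilyl)oxy]-7-methoxy-2,6-dimethylheptanal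
Product: 21 (2E,4S,5R,6S,8S,9R)-9-[3-bromo-2,5-bis(methoxymethoxy)phenyl]-5,6-bis[(tert-butyldimethylsilyl)oxy]-9-methoxy-2,4,8-trimethylnon-2-enal
Conditions: Ph3P=C(Me)CHO, toluene, 90 °C
Reagents that add atoms: 2-(triphenylphosphoranylidene)propanal, CC(C=O)=P(c1ccccc1)(c1ccccc1)c1ccccc1
Why: Wittig olefination with the stabilised formyl ylide gives the (E)-trisubstituted C8=C9 enal under thermodynamic control and delivers C7 directly at the aldehyde oxidation level.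

Step 15
Reactants: 22 (R)-4-benzyl-2-oxazolidinone
Product: 23 (R)-4-benzyl-3-(2-methoxyacetyl)oxazolidin-2-one
Conditions: MeOCH2COCl, Et3N, DMAP (cat.), CH2Cl2, 0 °C → rt
Reagents that add atoms: methoxyacetyl chloride, COCC(=O)Cl
Why: DMAP-catalysed N-acylation of the oxazolidinone gives the glycolate imide needed for the auxiliary-controlled aldol.

Step 16
Reactants: 23 (R)-4-benzyl-3-(2-methoxyacetyl)oxazolidin-2-one; 21 (2E,4S,5R,6S,8S,9R)-9-[3-bromo-2,5-bis(methoxymethoxy)phenyl]-5,6-bis[(tert-butyldimethylsilyl)oxy]-9-methoxy-2,4,8-trimethylnon-2-enal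
Product: 26 (R)-4-benzyl-3-[(2R,3S,4E,6S,7R,8S,10S,11R)-11-[3-bromo-2,5-bis(methoxymethoxy)phenyl]-7,8-bis[(tert-butyldimethylsilyl)oxy]-3-hydroxy-2,11-dimethoxy-4,6,10-trimethylundec-4-enoyl]oxazolidin-2-one, via dibutylboron enolate 24 (not isolated), via dibutylboron aldolate 25 (not isolated)
Conditions: 23, Bu2BOTf, Et3N, CH2Cl2, −78 → 0 °C; 21, −78 → 0 °C; then pH 7 buffer, MeOH, H2O2, 0 °C
Reagents that add atoms: none
Why: Evans syn aldol: the (Z)-boron enolate of the glycolate imide adds through a chair Zimmerman–Traxler transition state on the enolate face away from the benzyl group, so the (R)-auxiliary sets the syn C6-methoxy/C7-hydroxyl pair with the target configuration.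

Step 17
Reactants: 26 (R)-4-benzyl-3-[(2R,3S,4E,6S,7R,8S,10S,11R)-11-[3-bromo-2,5-bis(methoxymethoxy)phenyl]-7,8-bis[(tert-butyldimethylsilyl)oxy]-3-hydroxy-2,11-dimethoxy-4,6,10-trimethylundec-4-enoyl]oxazolidin-2-one
Product: 27 (2R,3S,4E,6S,7R,8S,10S,11R)-11-[3-bromo-2,5-bis(methoxymethoxy)phenyl]-7,8-bis[(tert-butyldimethylsilyl)oxy]-3-hydroxy-N,2,11-trimethoxy-N,4,6,10-tetramethylundec-4-enamide
Conditions: AlMe3, MeONHMe·HCl, THF, −20 → 0 °C
Reagents that add atoms: N,O-dimethylhydroxylamine hydrochloride, CNOC.Cl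
Why: Weinreb transamination: the aluminium amide, guided by the free β-hydroxyl, attacks the exocyclic imide carbonyl and releases the auxiliary without retro-aldol cleavage.

Step 18
Reactants: 27 (2R,3S,4E,6S,7R,8S,10S,11R)-11-[3-bromo-2,5-bis(methoxymethoxy)phenyl]-7,8-bis[(tert-butyldimethylsilyl)oxy]-3-hydroxy-N,2,11-trimethoxy-N,4,6,10-tetramethylundec-4-enamide
Product: 28 (2R,3S,4E,6S,7R,8S,10S,11R)-11-[3-bromo-2,5-bis(methoxymethoxy)phenyl]-7,8-bis[(tert-butyldimethylsilyl)oxy]-N,2,11-trimethoxy-N,4,6,10-tetramethyl-3-[(triethylsilyl)oxy]undec-4-enamide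
Conditions: TESCl, imidazole, DMAP (cat.), DMF, 0 °C → rt
Reagents that add atoms: chlorotriethylsilane, CC[Si](Cl)(CC)CC
Why: Silylation gives a C7 triethylsilyl ether, chosen because it can later be removed in the presence of the two tert-butyldimethylsilyl ethers.

Step 19
Reactants: 28 (2R,3S,4E,6S,7R,8S,10S,11R)-11-[3-bromo-2,5-bis(methoxymethoxy)phenyl]-7,8-bis[(tert-butyldimethylsilyl)oxy]-N,2,11-trimethoxy-N,4,6,10-tetramethyl-3-[(triethylsilyl)oxy]undec-4-enamide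
Product: 29 (2R,3S,4E,6S,7R,8S,10S,11R)-11-[3-bromo-2,5-bis(methoxymethoxy)phenyl]-7,8-bis[(tert-butyldimethylsilyl)oxy]-2,11-dimethoxy-4,6,10-trimethyl-3-[(triethylsilyl)oxy]undec-4-enal
Conditions: i-Bu2AlH, THF, −78 °C; Rochelle salt work-up
Reagents that add atoms: none
Why: Weinreb amide reduction stops at the chelated tetrahedral aluminium intermediate, which gives the C5 aldehyde only on work-up, so the α-methoxy centre C6 never meets base.

Step 20
Reactants: 29 (2R,3S,4E,6S,7R,8S,10S,11R)-11-[3-bromo-2,5-bis(methoxymethoxy)phenyl]-7,8-bis[(tert-butyldimethylsilyl)oxy]-2,11-dimethoxy-4,6,10-trimethyl-3-[(triethylsilyl)oxy]undec-4-enal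
Product: 30 methyl (2Z,4S,5S,6E,8S,9R,10S,12S,13R)-13-[3-bromo-2,5-bis(methoxymethoxy)phenyl]-9,10-bis[(tert-butyldimethylsilyl)oxy]-4,13-dimethoxy-6,8,12-trimethyl-5-[(triethylsilyl)oxy]trideca-2,6-dienoate
Conditions: (CF3CH2O)2P(O)CH2CO2Me, KN(SiMe3)2, 18-crown-6, THF, −78 °C
Reagents that add atoms: methyl 2-[bis(2,2,2-trifluoroethoxy)phosphoryl]acetate, COC(=O)CP(=O)(OCC(F)(F)F)OCC(F)(F)F
Why: Still–Gennari olefination: the electron-poor phosphonate with a dissociated potassium counter-ion eliminates fast and irreversibly from the kinetic adduct, which should give the (Z)-C4=C5 enoate.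

Step 21
Reactants: 30 methyl (2Z,4S,5S,6E,8S,9R,10S,12S,13R)-13-[3-bromo-2,5-bis(methoxymethoxy)phenyl]-9,10-bis[(tert-butyldimethylsilyl)oxy]-4,13-dimethoxy-6,8,12-trimethyl-5-[(triethylsilyl)oxy]trideca-2,6-dienoate
Product: 31 (2Z,4S,5S,6E,8S,9R,10S,12S,13R)-13-[3-bromo-2,5-bis(methoxymethoxy)phenyl]-9,10-bis[(tert-butyldimethylsilyl)oxy]-4,13-dimethoxy-6,8,12-trimethyl-5-[(triethylsilyl)oxy]trideca-2,6-dien-1-ol
Conditions: i-Bu2AlH, CH2Cl2, −78 °C
Reagents that add atoms: none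
Why: 1,2-Reduction of the enoate at low temperature gives the allylic alcohol with the Z geometry retained.

Step 22
Reactants: 31 (2Z,4S,5S,6E,8S,9R,10S,12S,13R)-13-[3-bromo-2,5-bis(methoxymethoxy)phenyl]-9,10-bis[(tert-butyldimethylsilyl)oxy]-4,13-dimethoxy-6,8,12-trimethyl-5-[(triethylsilyl)oxy]trideca-2,6-dien-1-ol
Product: 32 (2Z,4S,5S,6E,8S,9R,10S,12S,13R)-13-[3-bromo-2,5-bis(methoxymethoxy)phenyl]-9,10-bis[(tert-butyldimethylsilyl)oxy]-4,13-dimethoxy-6,8,12-trimethyl-5-[(triethylsilyl)oxy]trideca-2,6-dienal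
Conditions: MnO2, CH2Cl2, rt
Reagents that add atoms: none
Why: Neutral heterogeneous allylic oxidation gives the (Z)-enal, which is used at once so that it has little chance to isomerise.

Step 23
Reactants: 32 (2Z,4S,5S,6E,8S,9R,10S,12S,13R)-13-[3-bromo-2,5-bis(methoxymethoxy)phenyl]-9,10-bis[(tert-butyldimethylsilyl)oxy]-4,13-dimethoxy-6,8,12-trimethyl-5-[(triethylsilyl)oxy]trideca-2,6-dienal
Product: 33 ethyl (2E,4Z,6S,7S,8E,10S,11R,12S,14S,15R)-15-[3-bromo-2,5-bis(methoxymethoxy)phenyl]-11,12-bis[(tert-butyldimethylsilyl)oxy]-6,15-dimethoxy-2,8,10,14-tetramethyl-7-[(triethylsilyl)oxy]pentadeca-2,4,8-trienoate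
Conditions: Ph3P=C(Me)CO2Et, CH2Cl2, rt
Reagents that add atoms: ethyl 2-(triphenylphosphoranylidene)propanoate, CCOC(=O)C(C)=P(c1ccccc1)(c1ccccc1)c1ccccc1
Why: Wittig olefination with the stabilised ylide forms C2=C3 with E geometry under mild neutral conditions that leave the 4Z alkene unchanged.

Step 24
Reactants: 33 ethyl (2E,4Z,6S,7S,8E,10S,11R,12S,14S,15R)-15-[3-bromo-2,5-bis(methoxymethoxy)phenyl]-11,12-bis[(tert-butyldimethylsilyl)oxy]-6,15-dimethoxy-2,8,10,14-tetramethyl-7-[(triethylsilyl)oxy]pentadeca-2,4,8-trienoate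
Product: 34 (2E,4Z,6S,7S,8E,10S,11R,12S,14S,15R)-15-[3-bromo-2,5-bis(methoxymethoxy)phenyl]-11,12-bis[(tert-butyldimethylsilyl)oxy]-6,15-dimethoxy-2,8,10,14-tetramethyl-7-[(triethylsilyl)oxy]pentadeca-2,4,8-trienamide
Conditions: AlMe3, NH4Cl, toluene, 0 → 50 °C
Reagents that add atoms: ammonium chloride, [NH4+].[Cl-]
Why: Weinreb aminolysis: the aluminium amide formed from AlMe3 and NH4Cl converts the ester directly into the primary amide, with no activated acyl derivative and no free base that could isomerise the diene.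

Step 25
Reactants: 34 (2E,4Z,6S,7S,8E,10S,11R,12S,14S,15R)-15-[3-bromo-2,5-bis(methoxymethoxy)phenyl]-11,12-bis[(tert-butyldimethylsilyl)oxy]-6,15-dimethoxy-2,8,10,14-tetramethyl-7-[(triethylsilyl)oxy]pentadeca-2,4,8-trienamide
Product: 35 protected macrolactam: (2E,4Z,6S,7S,8E,10S,11R,12S,14S,15R)-19-membered lactam (N on C20) with 7-O-triethylsilyl, 11,12-bis-O-tert-butyldimethylsilyl and 18,21-bis-O-methoxymethyl groups
Conditions: CuI (30 mol%), trans-N,N'-dimethylcyclohexane-1,2-diamine (60 mol%), K2CO3, toluene (0.005 M), 110 °C, argon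
Reagents that add atoms: none
Why: This is an intramolecular Goldberg amidation, whose closest precedent is the copper/diamine-catalysed N-arylation of primary amides with aryl bromides and its use for macrolactams: K2CO3 and diamine-ligated monovalent copper turn the primary amide into a copper amidate, which activates the C20–Br bond to give a trivalent copper aryl amidate, and reductive elimination forms N–C20. The 19-membered ring closes end-to-end at an sp2 carbon, a macrocyclic closure with the breaking C–Br bond outside the new ring, and it is favoured over oligomerisation by high dilution and by the C21 methoxymethoxy oxygen, which can hold copper next to the bromide. No stereocentre is formed. Because there is no acyl activation, the dienoyl unit cannot isomerise through a ketene or an activated ester, so the 2E and 4Z alkenes should be retained. The step needs N-arylation over O-arylation and ring closure over intermolecular coupling: the diamine ligand makes the amidate the preferred nucleophile, every hydroxyl is masked as a silyl ether or acetal, and a primary amide is the most reactive amide class, so the secondary anilide product should not be arylated again.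

Step 26
Reactants: 35 protected macrolactam
Product: 36 C7 alcohol of the macrolactam (11,12-bis-O-tert-butyldimethylsilyl, 18,21-bis-O-methoxymethyl)
Conditions: PPTS, MeOH/CH2Cl2, 0 °C → rt
Reagents that add atoms: none
Why: Mild acid-catalysed methanolysis removes the triethylsilyl ether, which is far more labile than the hindered secondary tert-butyldimethylsilyl ethers and the aryl acetals.

Step 27
Reactants: 36 C7 alcohol of the macrolactam
Product: 38 C7 carbamate of the macrolactam (11,12-bis-O-tert-butyldimethylsilyl, 18,21-bis-O-methoxymethyl), via N-trichloroacetyl carbamate 37 (not isolated)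
Conditions: Cl3CC(O)NCO, CH2Cl2, 0 °C; then K2CO3, MeOH, rt
Reagents that add atoms: trichloroacetyl isocyanate, O=C=NC(=O)C(Cl)(Cl)Cl
Why: The hindered C7 hydroxyl adds to the highly electrophilic acyl isocyanate and mild methanolysis then removes the trichloroacetyl group (Kočovský carbamate synthesis), conditions to which silyl ethers, acetals and the dienamide are inert.

Step 28
Reactants: 38 C7 carbamate of the macrolactam
Product: 39 11,12-diol C7 carbamate (18,21-bis-O-methoxymethyl)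
Conditions: HF·pyridine, pyridine, THF, 0 °C → rt
Reagents that add atoms: none
Why: Buffered fluoride desilylation cleaves both tert-butyldimethylsilyl ethers while the carbamate, the aryl acetals and the alkenes are untouched.

Step 29
Reactants: 39 11,12-diol C7 carbamate (18,21-bis-O-methoxymethyl)
Product: 40 CNP0523404.1
Conditions: HCl (1.25 M in MeOH), 0 °C → rt, argon
Reagents that add atoms: none
Why: Acid-catalysed acetal exchange with methanol frees both phenols under mild conditions, since a phenol is a good leaving group from the protonated acetal, and exclusion of air keeps the aminohydroquinone from oxidising.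

**Compound list**

1 | 2,5-dihydroxybenzaldehyde | O=Cc1cc(O)ccc1O | starting material
2 | 3-bromo-2,5-dihydroxybenzaldehyde | O=Cc1cc(O)cc(Br)c1O | intermediate
3 | 3-bromo-2,5-bis(methoxymethoxy)benzaldehyde | O=Cc1cc(OCOC)cc(Br)c1OCOC | intermediate
4 | diisopinocampheylborinate ester of 5 | C=C[C@H](C)[C@@H](OB([C@H]1C[C@H]2C[C@@H]([C@@H]1C)C2(C)C)[C@H]1C[C@H]2C[C@@H]([C@@H]1C)C2(C)C)c1cc(OCOC)cc(Br)c1OCOC | intermediate (not isolated)
5 | (1R,2S)-1-[3-bromo-2,5-bis(methoxymethoxy)phenyl]-2-methylbut-3-en-1-ol | C=C[C@H](C)[C@@H](O)c1cc(OCOC)cc(Br)c1OCOC | intermediate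
6 | 1-bromo-3-[(1R,2S)-1-methoxy-2-methylbut-3-en-1-yl]-2,5-bis(methoxymethoxy)benzene | C=C[C@H](C)[C@@H](OC)c1cc(OCOC)cc(Br)c1OCOC | intermediate
7 | B-alkyl-9-borabicyclononane from 6 (boron on C12) | C1CC2CCCC(C1)B2CC[C@H](C)[C@@H](OC)c1cc(OCOC)cc(Br)c1OCOC | intermediate (not isolated)
8 | (3S,4R)-4-[3-bromo-2,5-bis(methoxymethoxy)phenyl]-4-methoxy-3-methylbutan-1-ol | OCC[C@H](C)[C@@H](OC)c1cc(OCOC)cc(Br)c1OCOC | intermediate
9 | (3S,4R)-4-[3-bromo-2,5-bis(methoxymethoxy)phenyl]-4-methoxy-3-methylbutanal | O=CC[C@H](C)[C@@H](OC)c1cc(OCOC)cc(Br)c1OCOC | intermediate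
10 | diisopinocampheylborinate ester of 11 | C=CC[C@@H](OB([C@H]1C[C@H]2C[C@@H]([C@@H]1C)C2(C)C)[C@H]1C[C@H]2C[C@@H]([C@@H]1C)C2(C)C)C[C@H](C)[C@@H](OC)c1cc(OCOC)cc(Br)c1OCOC | intermediate (not isolated)
11 | (4R,6S,7R)-7-[3-bromo-2,5-bis(methoxymethoxy)phenyl]-7-methoxy-6-methylhept-1-en-4-ol | C=CC[C@@H](O)C[C@H](C)[C@@H](OC)c1cc(OCOC)cc(Br)c1OCOC | intermediate
12 | tert-butyl{[(4R,6S,7R)-7-[3-bromo-2,5-bis(methoxymethoxy)phenyl]-7-methoxy-6-methylhept-1-en-4-yl]oxy}dimethylsilane | C=CC[C@@H](O[Si](C)(C)C(C)(C)C)C[C@H](C)[C@@H](OC)c1cc(OCOC)cc(Br)c1OCOC | intermediate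
13 | tert-butyl{[(2E,4S,6S,7R)-7-[3-bromo-2,5-bis(methoxymethoxy)phenyl]-7-methoxy-6-methylhept-2-en-4-yl]oxy}dimethylsilane | C/C=C/[C@@H](O[Si](C)(C)C(C)(C)C)C[C@H](C)[C@@H](OC)c1cc(OCOC)cc(Br)c1OCOC | intermediate
14 | 2,3-diol from 13 (mixture at the two new carbinols) | CC(O)C(O)[C@@H](O[Si](C)(C)C(C)(C)C)C[C@H](C)[C@@H](OC)c1cc(OCOC)cc(Br)c1OCOC | intermediate (not isolated)
15 | (2S,4S,5R)-5-[3-bromo-2,5-bis(methoxymethoxy)phenyl]-2-[(tert-butyldimethylsilyl)oxy]-5-methoxy-4-methylpentanal | O=C[C@@H](O[Si](C)(C)C(C)(C)C)C[C@H](C)[C@@H](OC)c1cc(OCOC)cc(Br)c1OCOC | intermediate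
16 | diisopinocampheylborinate ester of 17 | C=C[C@H](C)[C@@H](OB([C@H]1C[C@H]2C[C@@H]([C@@H]1C)C2(C)C)[C@H]1C[C@H]2C[C@@H]([C@@H]1C)C2(C)C)[C@@H](O[Si](C)(C)C(C)(C)C)C[C@H](C)[C@@H](OC)c1cc(OCOC)cc(Br)c1OCOC | intermediate (not isolated)
17 | (3S,4R,5S,7S,8R)-8-[3-bromo-2,5-bis(methoxymethoxy)phenyl]-5-[(tert-butyldimethylsilyl)oxy]-8-methoxy-3,7-dimethyloct-1-en-4-ol | C=C[C@H](C)[C@@H](O)[C@@H](O[Si](C)(C)C(C)(C)C)C[C@H](C)[C@@H](OC)c1cc(OCOC)cc(Br)c1OCOC | intermediate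
18 | (3S,4R,5S,7S,8R)-8-[3-bromo-2,5-bis(methoxymethoxy)phenyl]-4,5-bis[(tert-butyldimethylsilyl)oxy]-8-methoxy-3,7-dimethyloct-1-ene | C=C[C@H](C)[C@@H](O[Si](C)(C)C(C)(C)C)[C@@H](O[Si](C)(C)C(C)(C)C)C[C@H](C)[C@@H](OC)c1cc(OCOC)cc(Br)c1OCOC | intermediate
19 | 1,2-diol from 18 (mixture at the new carbinol) | OCC(O)[C@H](C)[C@@H](O[Si](C)(C)C(C)(C)C)[C@@H](O[Si](C)(C)C(C)(C)C)C[C@H](C)[C@@H](OC)c1cc(OCOC)cc(Br)c1OCOC | intermediate (not isolated)
20 | (2R,3R,4S,6S,7R)-7-[3-bromo-2,5-bis(methoxymethoxy)phenyl]-3,4-bis[(tert-butyldimethylsilyl)oxy]-7-methoxy-2,6-dimethylheptanal | O=C[C@H](C)[C@@H](O[Si](C)(C)C(C)(C)C)[C@@H](O[Si](C)(C)C(C)(C)C)C[C@H](C)[C@@H](OC)c1cc(OCOC)cc(Br)c1OCOC | intermediate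
21 | (2E,4S,5R,6S,8S,9R)-9-[3-bromo-2,5-bis(methoxymethoxy)phenyl]-5,6-bis[(tert-butyldimethylsilyl)oxy]-9-methoxy-2,4,8-trimethylnon-2-enal | O=C/C(C)=C/[C@H](C)[C@@H](O[Si](C)(C)C(C)(C)C)[C@@H](O[Si](C)(C)C(C)(C)C)C[C@H](C)[C@@H](OC)c1cc(OCOC)cc(Br)c1OCOC | intermediate
22 | (R)-4-benzyl-2-oxazolidinone | O=C1N[C@H](Cc2ccccc2)CO1 | starting material
23 | (R)-4-benzyl-3-(2-methoxyacetyl)oxazolidin-2-one | COCC(=O)N1[C@H](Cc2ccccc2)COC1=O | intermediate
24 | (Z)-dibutylboron enolate of 23 | CO/C=C(\OB(CCCC)CCCC)N1[C@H](Cc2ccccc2)COC1=O | intermediate (not isolated)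
25 | dibutylboron aldolate of 26 | O=C1OC[C@@H](Cc2ccccc2)N1C(=O)[C@H](OC)[C@@H](OB(CCCC)CCCC)/C(C)=C/[C@H](C)[C@@H](O[Si](C)(C)C(C)(C)C)[C@@H](O[Si](C)(C)C(C)(C)C)C[C@H](C)[C@@H](OC)c1cc(OCOC)cc(Br)c1OCOC | intermediate (not isolated)
26 | (R)-4-benzyl-3-[(2R,3S,4E,6S,7R,8S,10S,11R)-11-[3-bromo-2,5-bis(methoxymethoxy)phenyl]-7,8-bis[(tert-butyldimethylsilyl)oxy]-3-hydroxy-2,11-dimethoxy-4,6,10-trimethylundec-4-enoyl]oxazolidin-2-one | O=C1OC[C@@H](Cc2ccccc2)N1C(=O)[C@H](OC)[C@@H](O)/C(C)=C/[C@H](C)[C@@H](O[Si](C)(C)C(C)(C)C)[C@@H](O[Si](C)(C)C(C)(C)C)C[C@H](C)[C@@H](OC)c1cc(OCOC)cc(Br)c1OCOC | intermediate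
27 | (2R,3S,4E,6S,7R,8S,10S,11R)-11-[3-bromo-2,5-bis(methoxymethoxy)phenyl]-7,8-bis[(tert-butyldimethylsilyl)oxy]-3-hydroxy-N,2,11-trimethoxy-N,4,6,10-tetramethylundec-4-enamide | CON(C)C(=O)[C@H](OC)[C@@H](O)/C(C)=C/[C@H](C)[C@@H](O[Si](C)(C)C(C)(C)C)[C@@H](O[Si](C)(C)C(C)(C)C)C[C@H](C)[C@@H](OC)c1cc(OCOC)cc(Br)c1OCOC | intermediate
28 | 3-O-triethylsilyl ether of 27 | CON(C)C(=O)[C@H](OC)[C@@H](O[Si](CC)(CC)CC)/C(C)=C/[C@H](C)[C@@H](O[Si](C)(C)C(C)(C)C)[C@@H](O[Si](C)(C)C(C)(C)C)C[C@H](C)[C@@H](OC)c1cc(OCOC)cc(Br)c1OCOC | intermediate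
29 | (2R,3S,4E,6S,7R,8S,10S,11R)-11-[3-bromo-2,5-bis(methoxymethoxy)phenyl]-7,8-bis[(tert-butyldimethylsilyl)oxy]-2,11-dimethoxy-4,6,10-trimethyl-3-[(triethylsilyl)oxy]undec-4-enal | O=C[C@H](OC)[C@@H](O[Si](CC)(CC)CC)/C(C)=C/[C@H](C)[C@@H](O[Si](C)(C)C(C)(C)C)[C@@H](O[Si](C)(C)C(C)(C)C)C[C@H](C)[C@@H](OC)c1cc(OCOC)cc(Br)c1OCOC | intermediate
30 | methyl (2Z,4S,5S,6E,8S,9R,10S,12S,13R)-13-[3-bromo-2,5-bis(methoxymethoxy)phenyl]-9,10-bis[(tert-butyldimethylsilyl)oxy]-4,13-dimethoxy-6,8,12-trimethyl-5-[(triethylsilyl)oxy]trideca-2,6-dienoate | COC(=O)/C=C\[C@H](OC)[C@@H](O[Si](CC)(CC)CC)/C(C)=C/[C@H](C)[C@@H](O[Si](C)(C)C(C)(C)C)[C@@H](O[Si](C)(C)C(C)(C)C)C[C@H](C)[C@@H](OC)c1cc(OCOC)cc(Br)c1OCOC | intermediate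
31 | (2Z,4S,5S,6E,8S,9R,10S,12S,13R)-13-[3-bromo-2,5-bis(methoxymethoxy)phenyl]-9,10-bis[(tert-butyldimethylsilyl)oxy]-4,13-dimethoxy-6,8,12-trimethyl-5-[(triethylsilyl)oxy]trideca-2,6-dien-1-ol | OC/C=C\[C@H](OC)[C@@H](O[Si](CC)(CC)CC)/C(C)=C/[C@H](C)[C@@H](O[Si](C)(C)C(C)(C)C)[C@@H](O[Si](C)(C)C(C)(C)C)C[C@H](C)[C@@H](OC)c1cc(OCOC)cc(Br)c1OCOC | intermediate
32 | (2Z,4S,5S,6E,8S,9R,10S,12S,13R)-13-[3-bromo-2,5-bis(methoxymethoxy)phenyl]-9,10-bis[(tert-butyldimethylsilyl)oxy]-4,13-dimethoxy-6,8,12-trimethyl-5-[(triethylsilyl)oxy]trideca-2,6-dienal | O=C/C=C\[C@H](OC)[C@@H](O[Si](CC)(CC)CC)/C(C)=C/[C@H](C)[C@@H](O[Si](C)(C)C(C)(C)C)[C@@H](O[Si](C)(C)C(C)(C)C)C[C@H](C)[C@@H](OC)c1cc(OCOC)cc(Br)c1OCOC | intermediate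
33 | ethyl (2E,4Z,6S,7S,8E,10S,11R,12S,14S,15R)-15-[3-bromo-2,5-bis(methoxymethoxy)phenyl]-11,12-bis[(tert-butyldimethylsilyl)oxy]-6,15-dimethoxy-2,8,10,14-tetramethyl-7-[(triethylsilyl)oxy]pentadeca-2,4,8-trienoate | CCOC(=O)/C(C)=C/C=C\[C@H](OC)[C@@H](O[Si](CC)(CC)CC)/C(C)=C/[C@H](C)[C@@H](O[Si](C)(C)C(C)(C)C)[C@@H](O[Si](C)(C)C(C)(C)C)C[C@H](C)[C@@H](OC)c1cc(OCOC)cc(Br)c1OCOC | intermediate
34 | (2E,4Z,6S,7S,8E,10S,11R,12S,14S,15R)-15-[3-bromo-2,5-bis(methoxymethoxy)phenyl]-11,12-bis[(tert-butyldimethylsilyl)oxy]-6,15-dimethoxy-2,8,10,14-tetramethyl-7-[(triethylsilyl)oxy]pentadeca-2,4,8-trienamide (seco amide) | NC(=O)/C(C)=C/C=C\[C@H](OC)[C@@H](O[Si](CC)(CC)CC)/C(C)=C/[C@H](C)[C@@H](O[Si](C)(C)C(C)(C)C)[C@@H](O[Si](C)(C)C(C)(C)C)C[C@H](C)[C@@H](OC)c1cc(OCOC)cc(Br)c1OCOC | intermediate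
35 | protected macrolactam (7-O-triethylsilyl, 11,12-bis-O-tert-butyldimethylsilyl, 18,21-bis-O-methoxymethyl; 2E,4Z,6S,7S,8E,10S,11R,12S,14S,15R) | CO[C@H]1/C=C\C=C(/C)C(=O)Nc2cc(OCOC)cc(c2OCOC)[C@H](OC)[C@@H](C)C[C@H](O[Si](C)(C)C(C)(C)C)[C@H](O[Si](C)(C)C(C)(C)C)[C@@H](C)/C=C(\C)[C@@H]1O[Si](CC)(CC)CC | intermediate
36 | C7 alcohol of the macrolactam (11,12-bis-O-tert-butyldimethylsilyl, 18,21-bis-O-methoxymethyl) | CO[C@H]1/C=C\C=C(/C)C(=O)Nc2cc(OCOC)cc(c2OCOC)[C@H](OC)[C@@H](C)C[C@H](O[Si](C)(C)C(C)(C)C)[C@H](O[Si](C)(C)C(C)(C)C)[C@@H](C)/C=C(\C)[C@@H]1O | intermediate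
37 | C7 N-trichloroacetyl carbamate of the macrolactam | CO[C@H]1/C=C\C=C(/C)C(=O)Nc2cc(OCOC)cc(c2OCOC)[C@H](OC)[C@@H](C)C[C@H](O[Si](C)(C)C(C)(C)C)[C@H](O[Si](C)(C)C(C)(C)C)[C@@H](C)/C=C(\C)[C@@H]1OC(=O)NC(=O)C(Cl)(Cl)Cl | intermediate (not isolated)
38 | C7 carbamate of the macrolactam (11,12-bis-O-tert-butyldimethylsilyl, 18,21-bis-O-methoxymethyl) | CO[C@H]1/C=C\C=C(/C)C(=O)Nc2cc(OCOC)cc(c2OCOC)[C@H](OC)[C@@H](C)C[C@H](O[Si](C)(C)C(C)(C)C)[C@H](O[Si](C)(C)C(C)(C)C)[C@@H](C)/C=C(\C)[C@@H]1OC(N)=O | intermediate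
39 | 11,12-diol C7 carbamate (18,21-bis-O-methoxymethyl) | CO[C@H]1/C=C\C=C(/C)C(=O)Nc2cc(OCOC)cc(c2OCOC)[C@H](OC)[C@@H](C)C[C@H](O)[C@H](O)[C@@H](C)/C=C(\C)[C@@H]1OC(N)=O | intermediate
40 | CNP0523404.1 (2E,4Z,6S,7S,8E,10S,11R,12S,14S,15R; 7-O-carbamoyl-11,12,18,21-tetrahydroxy-6,15-dimethoxy macrolactam) | CO[C@H]1/C=C\C=C(/C)C(=O)Nc2cc(O)cc(c2O)[C@H](OC)[C@@H](C)C[C@H](O)[C@H](O)[C@@H](C)/C=C(\C)[C@@H]1OC(N)=O | target

**Step count**

Total steps: 29. Longest linear sequence: 28 (steps 1–14 and 16–29 from 1; step 15 prepares the glycolate imide).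

**Steps most likely to fail**

1. Step 25 (macrolactamisation). Oxidative addition at the hindered, electron-rich C20–Br bond may be slow, so that intermolecular coupling, oligomerisation or loss of bromine competes, and long heating may erode the 4Z geometry. The fallback forms N–C20 intermolecularly and closes the ring at C2=C3 instead. It sets out from allylic alcohol 31: copper/diamine-catalysed amidation of its aryl bromide with 2-(diethoxyphosphoryl)propanamide would give anilide phosphonate F1. MnO2 oxidation would give enal phosphonate F2. An intramolecular Horner–Wadsworth–Emmons reaction (LiCl, i-Pr2NEt, MeCN, high dilution) would then form the 2E alkene and return to the route at macrolactam 35.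

2. Step 9 (alkene isomerisation). The double bond may migrate incompletely, or migrate further to a silyl enol ether. The fallback sets the C12 carbinol by ketone reduction instead of allylboration and trimming. It sets out from aldehyde 9: addition of 2-methylprop-1-enylmagnesium bromide would give allylic alcohol F3 as both C12 epimers, and Dess–Martin oxidation would give enone F4. Reduction with BH3·SMe2 and the (R)-2-methyl-CBS-oxazaborolidine catalyst would give allylic alcohol F5, and TBSCl/imidazole would give silyl ether F6. Lemieux–Johnson cleavage (OsO4, NaIO4, 2,6-lutidine) of F6 returns to the route at aldehyde 15.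

3. Step 29 (acetal cleavage). Once the C21 phenol is free, acid may ionise the C15 benzylic methyl ether through an ortho-quinone methide, causing loss or epimerisation. Acid may also solvolyse the allylic C7 carbamate, and air may oxidise the aminohydroquinone. The fallback removes the acetals oxidatively and then reduces. It sets out from diol 39: (NH4)2Ce(NO3)6 in MeCN/H2O at 0 °C would dealkylate the 18,21-bis(methoxymethoxy)arene to quinone F7, and aqueous Na2S2O4 would reduce F7 to the hydroquinone, returning to the route at 40.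

**Further compounds**

F1 | step 25 | anilide phosphonate: N-aryl 2-(diethoxyphosphoryl)propanamide of the C3–C21 allylic alcohol | OC/C=C\[C@H](OC)[C@@H](O[Si](CC)(CC)CC)/C(C)=C/[C@H](C)[C@@H](O[Si](C)(C)C(C)(C)C)[C@@H](O[Si](C)(C)C(C)(C)C)C[C@H](C)[C@@H](OC)c1cc(OCOC)cc(NC(=O)C(C)P(=O)(OCC)OCC)c1OCOC
F2 | step 25 | enal phosphonate: (Z)-enal derived from F1 | O=C/C=C\[C@H](OC)[C@@H](O[Si](CC)(CC)CC)/C(C)=C/[C@H](C)[C@@H](O[Si](C)(C)C(C)(C)C)[C@@H](O[Si](C)(C)C(C)(C)C)C[C@H](C)[C@@H](OC)c1cc(OCOC)cc(NC(=O)C(C)P(=O)(OCC)OCC)c1OCOC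
F3 | step 9 | allylic alcohol (both C12 epimers) from 9 and 2-methylprop-1-enylmagnesium bromide | CC(C)=CC(O)C[C@H](C)[C@@H](OC)c1cc(OCOC)cc(Br)c1OCOC
F4 | step 9 | enone: (5S,6R)-6-[3-bromo-2,5-bis(methoxymethoxy)phenyl]-6-methoxy-2,5-dimethylhex-2-en-4-one | CC(C)=CC(=O)C[C@H](C)[C@@H](OC)c1cc(OCOC)cc(Br)c1OCOC
F5 | step 9 | allylic alcohol: (4S,6S,7R)-7-[3-bromo-2,5-bis(methoxymethoxy)phenyl]-7-methoxy-2,6-dimethylhept-2-en-4-ol | CC(C)=C[C@@H](O)C[C@H](C)[C@@H](OC)c1cc(OCOC)cc(Br)c1OCOC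
F6 | step 9 | silyl ether: tert-butyldimethylsilyl ether of F5 | CC(C)=C[C@@H](O[Si](C)(C)C(C)(C)C)C[C@H](C)[C@@H](OC)c1cc(OCOC)cc(Br)c1OCOC
F7 | step 29 | quinone: 18,21-benzoquinone form of 40 | CO[C@H]1/C=C\C=C(/C)C(=O)NC2=CC(=O)C=C(C2=O)[C@H](OC)[C@@H](C)C[C@H](O)[C@H](O)[C@@H](C)/C=C(\C)[C@@H]1OC(N)=O
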